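The route rests on cutting the bond between the benzylic CH2 on C3 of the oxolan-2-one ring and its guaiacyl ring. C3 carries OH and CH2Ar, a 2-arylethanol unit, which is the retron for opening an epoxide with an aryl-metal. The key step is therefore a strain-driven, copper-catalysed opening of a spiro-oxirane on C3 (a 1,5-dioxaspiro[2.4]heptan-4-one) by a 4-benzyloxy-3-methoxyphenyl Grignard reagent: it joins the halves and unveils the tertiary alcohol at once. The spiro-epoxide comes from dimethyl (R)-malate: Frater–Seebach benzylation sets C4, and a formaldehyde aldol of the hydroxy-lactone dianion, anti to the C4 side chain, sets C3.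

Key step: step 9

Remark: ring atoms are numbered as in oxolan-2-one (O1, C2 carbonyl, C3, C4, C5). Lactone 8 is the cis isomer that the malate route delivers; this is immaterial, because step 6 planarises C3 and rebuilds it under control of C4.

Step 1
Reactants: 1 4-(benzyloxy)-3-methoxybenzyl alcohol
Product: 2 4-(benzyloxy)-3-methoxybenzyl bromide
Conditions: PBr3 (0.4 equiv), Et2O, 0 °C
Reagents that add atoms: phosphorus tribromide, BrP(Br)Br
Why: PBr3 bromination of a primary benzylic alcohol (SN2 displacement of the phosphite ester by bromide) leaves the aryl ethers untouched, and the labile bromide is used at once.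

Step 2
Reactants: 3 dimethyl (R)-malate; 2 4-(benzyloxy)-3-methoxybenzyl bromide
Product: 4 dimethyl (2R,3S)-3-{[4-(benzyloxy)-3-methoxyphenyl]methyl}-2-hydroxybutanedioate (malate numbering, OH on C2)
Conditions: LiN(SiMe3)2 (2.1 equiv), THF, −78 to −20 °C; then 2, −78 to −10 °C; AcOH quench
Reagents that add atoms: none
Why: Frater–Seebach alkylation: the chelated lithium alkoxide–enolate dianion should be benzylated at C3 on the face opposite the C2 ester group, so the (R)-carbinol centre sets C3 as S; the minor C3 epimer must be removed here or at 8, because C2 is erased in step 6 and that epimer would end as the enantiomer.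

Step 3
Reactants: 4 dimethyl (2R,3S)-3-{[4-(benzyloxy)-3-methoxyphenyl]methyl}-2-hydroxybutanedioate
Product: 5 (2R,3S)-3-{[4-(benzyloxy)-3-methoxyphenyl]methyl}-2-hydroxybutanedioic acid
Conditions: LiOH·H2O (4 equiv), THF/H2O, 0 °C to rt; then 1 M HCl to pH 2
Reagents that add atoms: lithium hydroxide, [Li+].[OH-] (its oxygen becomes the OH of each carboxylic acid)
Why: Saponification of both methyl esters at or below room temperature, where the C3 centre of the carboxylate should not epimerise.

Step 4
Reactants: 5 (2R,3S)-3-{[4-(benzyloxy)-3-methoxyphenyl]methyl}-2-hydroxybutanedioic acid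
Product: 6 (2S)-3-[4-(benzyloxy)-3-methoxyphenyl]-2-[(4R)-2,2-dimethyl-5-oxo-1,3-dioxolan-4-yl]propanoic acid
Conditions: 2,2-dimethoxypropane (solvent), TsOH·H2O (cat.), rt
Reagents that add atoms: 2,2-dimethoxypropane, COC(C)(C)OC
Why: Acid-catalysed acetal exchange: the α-hydroxy acid closes the five-membered 1,3-dioxolan-4-one in preference to the six-membered ring open to the other acid, which stays free and is thereby differentiated.

Step 5
Reactants: 6 (2S)-3-[4-(benzyloxy)-3-methoxyphenyl]-2-[(4R)-2,2-dimethyl-5-oxo-1,3-dioxolan-4-yl]propanoic acid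
Product: 8 (3R,4R)-4-{[4-(benzyloxy)-3-methoxyphenyl]methyl}-3-hydroxyoxolan-2-one (cis), via hydroxy dioxolanone 7 (not isolated)
Conditions: BH3·SMe2 (1.5 equiv), THF, 0 °C to rt; MeOH quench; then TsOH·H2O (cat.), CH2Cl2, rt
Reagents that add atoms: none
Why: Borane reduces the free carboxylic acid chemoselectively beside the dioxolanone, and acid then drives intramolecular transesterification (5-exo-trig) of the new primary alcohol onto the dioxolanone carbonyl with loss of acetone; neither stereocentre is touched.

Step 6
Reactants: 8 (3R,4R)-4-{[4-(benzyloxy)-3-methoxyphenyl]methyl}-3-hydroxyoxolan-2-one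
Product: 9 (3S,4R)-4-{[4-(benzyloxy)-3-methoxyphenyl]methyl}-3-hydroxy-3-(hydroxymethyl)oxolan-2-one
Conditions: LiN(iPr)2 (2.3 equiv), THF/DMPU, −78 to −40 °C; CH2O (gas from cracked paraformaldehyde, excess), −78 °C; AcOH quench at −78 °C
Reagents that add atoms: formaldehyde, C=O
Why: Aldol hydroxymethylation of the α-hydroxy lactone dianion (lithium enediolate): deprotonation planarises C3 and formaldehyde should add to the face opposite the C4 arylmethyl group, as in trans-selective alkylations of 4-substituted butyrolactone enolates, so CH2OH ends trans and the hydroxyl cis to that group (3S).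

Step 7
Reactants: 9 (3S,4R)-4-{[4-(benzyloxy)-3-methoxyphenyl]methyl}-3-hydroxy-3-(hydroxymethyl)oxolan-2-one
Product: 11 (3S,7R)-7-{[4-(benzyloxy)-3-methoxyphenyl]methyl}-1,5-dioxaspiro[2.4]heptan-4-one, via primary tosylate 10 (not isolated)
Conditions: TsCl (1.1 equiv), Et3N, DMAP (cat.), CH2Cl2, 0 °C; then DBU (1.5 equiv), 0 °C to rt
Reagents that add atoms: p-toluenesulfonyl chloride, Cc1ccc(cc1)S(Cl)(=O)=O (supplies the tosyl group of 10, which is lost again on closure to 11)
Why: Selective sulfonylation of the primary hydroxyl followed by Williamson-type 3-exo-tet closure by the tertiary alkoxide; no bond to C3 is broken, so its configuration is retained.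

Step 8
Reactants: 12 4-bromo-2-methoxyphenol
Product: 13 1-(benzyloxy)-4-bromo-2-methoxybenzene
Conditions: BnBr, K2CO3, acetone, reflux
Reagents that add atoms: benzyl bromide, BrCc1ccccc1
Why: Williamson ether synthesis on the phenoxide gives the aryl donor with the same protecting group as the other half.

Step 9
Reactants: 11 (3S,7R)-7-{[4-(benzyloxy)-3-methoxyphenyl]methyl}-1,5-dioxaspiro[2.4]heptan-4-one; 13 1-(benzyloxy)-4-bromo-2-methoxybenzene
Product: 15 (3R,4R)-3,4-bis{[4-(benzyloxy)-3-methoxyphenyl]methyl}-3-hydroxyoxolan-2-one, via Grignard reagent 14 (not isolated)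
Conditions: 13, Mg turnings, THF, 40 °C (forms 14); 14 added slowly to 11 and CuI (10 mol%), THF, −40 to −20 °C; aq. NH4Cl
Reagents that add atoms: magnesium, [Mg] (held in intermediate 14 only; none remains in 15)
Why: Catalytic CuI converts Grignard reagent 14 into an arylcuprate, which attacks the unsubstituted oxirane carbon of 11 in SN2 fashion (oxidative addition of monovalent copper into the CH2–O bond to a trivalent alkyl(aryl)copper species, then reductive elimination), forming the aryl–CH2 bond and releasing the C3 alkoxide with relief of the oxirane ring strain. The closest known reaction type is the copper-catalysed opening of 2,2-disubstituted terminal epoxides and of 2-alkylglycidic esters by aryl Grignard reagents at the CH2 terminus. No ring is closed; the three-membered ring is opened. No new stereocentre is formed: the C3–O bond is never broken, so the tertiary carbinol keeps the configuration set in step 6, and the descriptor changes from 3S to 3R only because the CH2 carbon, having lost its oxygen, now ranks below ring carbon C4. The step needs regioselectivity, secured because the other oxirane carbon is quaternary and flanked by the lactone carbonyl, and chemoselectivity for the epoxide over the lactone C=O, secured by the ester-tolerant cuprate at low temperature and by slow addition of 14 so that free Grignard reagent does not accumulate.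

Step 10
Reactants: 15 (3R,4R)-3,4-bis{[4-(benzyloxy)-3-methoxyphenyl]methyl}-3-hydroxyoxolan-2-one
Product: 16 (+)-nortrachelogenin, (3R,4R)-3-hydroxy-3,4-bis[(4-hydroxy-3-methoxyphenyl)methyl]oxolan-2-one
Conditions: H2 (1 atm), 10% Pd/C, EtOAc/EtOH, rt
Reagents that add atoms: none
Why: Heterogeneous hydrogenolysis of the two aryl benzyl ethers; the lactone and the tertiary, non-benzylic alcohol are not reduced, so both stereocentres persist.

Compound list
1 | 4-(benzyloxy)-3-methoxybenzyl alcohol | OCc1ccc(OCc2ccccc2)c(OC)c1 | starting material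
2 | 4-(benzyloxy)-3-methoxybenzyl bromide | BrCc1ccc(OCc2ccccc2)c(OC)c1 | intermediate
3 | dimethyl (R)-malate | COC(=O)C[C@@H](O)C(=O)OC | starting material
4 | dimethyl (2R,3S)-3-{[4-(benzyloxy)-3-methoxyphenyl]methyl}-2-hydroxybutanedioate | COC(=O)[C@H](O)[C@H](Cc1ccc(OCc2ccccc2)c(OC)c1)C(=O)OC | intermediate
5 | (2R,3S)-3-{[4-(benzyloxy)-3-methoxyphenyl]methyl}-2-hydroxybutanedioic acid | OC(=O)[C@H](O)[C@H](Cc1ccc(OCc2ccccc2)c(OC)c1)C(O)=O | intermediate
6 | (2S)-3-[4-(benzyloxy)-3-methoxyphenyl]-2-[(4R)-2,2-dimethyl-5-oxo-1,3-dioxolan-4-yl]propanoic acid | CC1(C)OC(=O)[C@H](O1)[C@H](Cc2ccc(OCc3ccccc3)c(OC)c2)C(O)=O | intermediate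
7 | (5R)-5-{(2R)-1-[4-(benzyloxy)-3-methoxyphenyl]-3-hydroxypropan-2-yl}-2,2-dimethyl-1,3-dioxolan-4-one | CC1(C)OC(=O)[C@H](O1)[C@H](Cc2ccc(OCc3ccccc3)c(OC)c2)CO | intermediate (not isolated)
8 | (3R,4R)-4-{[4-(benzyloxy)-3-methoxyphenyl]methyl}-3-hydroxyoxolan-2-one (cis) | COc1cc(C[C@@H]2COC(=O)[C@@H]2O)ccc1OCc1ccccc1 | intermediate
9 | (3S,4R)-4-{[4-(benzyloxy)-3-methoxyphenyl]methyl}-3-hydroxy-3-(hydroxymethyl)oxolan-2-one | COc1cc(C[C@@H]2COC(=O)[C@@]2(O)CO)ccc1OCc1ccccc1 | intermediate
10 | [(3S,4R)-4-{[4-(benzyloxy)-3-methoxyphenyl]methyl}-3-hydroxy-2-oxooxolan-3-yl]methyl 4-methylbenzenesulfonate | COc1cc(C[C@@H]2COC(=O)[C@@]2(O)COS(=O)(=O)c2ccc(C)cc2)ccc1OCc1ccccc1 | intermediate (not isolated)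
11 | (3S,7R)-7-{[4-(benzyloxy)-3-methoxyphenyl]methyl}-1,5-dioxaspiro[2.4]heptan-4-one | COc1cc(C[C@@H]2COC(=O)[C@@]23CO3)ccc1OCc1ccccc1 | intermediate
12 | 4-bromo-2-methoxyphenol | COc1cc(Br)ccc1O | starting material
13 | 1-(benzyloxy)-4-bromo-2-methoxybenzene | COc1cc(Br)ccc1OCc1ccccc1 | intermediate
14 | [4-(benzyloxy)-3-methoxyphenyl]magnesium bromide | COc1cc([Mg]Br)ccc1OCc1ccccc1 | intermediate (not isolated)
15 | (3R,4R)-3,4-bis{[4-(benzyloxy)-3-methoxyphenyl]methyl}-3-hydroxyoxolan-2-one | COc1cc(C[C@@H]2COC(=O)[C@@]2(O)Cc2ccc(OCc3ccccc3)c(OC)c2)ccc1OCc1ccccc1 | intermediate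
16 | (+)-nortrachelogenin, (3R,4R)-3-hydroxy-3,4-bis[(4-hydroxy-3-methoxyphenyl)methyl]oxolan-2-one | COc1cc(C[C@@H]2COC(=O)[C@@]2(O)Cc2ccc(O)c(OC)c2)ccc1O | target

Total step count: 10. Longest linear sequence: 9 steps (steps 1 to 7, then 9 and 10); step 8 is a one-step branch.

Steps most likely to fail

Step 9 (key step). The free Grignard reagent may add to the lactone carbonyl, halide from the Schlenk equilibrium may open the epoxide before the cuprate does, or the cuprate may reduce the α,β-epoxy lactone by single-electron transfer. The fallback sets out from 11: the epoxide is opened at its CH2 carbon with LiI and AcOH in THF to give the iodohydrin (3R,4R)-4-{[4-(benzyloxy)-3-methoxyphenyl]methyl}-3-hydroxy-3-(iodomethyl)oxolan-2-one F1. F1 and aryl bromide 13 are then joined by a nickel-catalysed reductive cross-electrophile coupling (NiBr2·MeOCH2CH2OMe, 4,4'-di-tert-butyl-2,2'-bipyridine, Mn powder, DMA, rt), in which the alkyl radical from the carbon–iodine bond is captured by an arylnickel species. No organomagnesium reagent meets the lactone, and the route is rejoined at 15.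

Step 6. Dianion formation may be incomplete, the aldol may reverse with loss of formaldehyde on warming or quench, or the small electrophile may discriminate poorly between the two faces. The fallback sets out from 8: the same dianion (LiN(iPr)2, THF/DMPU, −78 °C) is C-alkylated with chloroiodomethane, a larger electrophile that reacts irreversibly and should enter trans to the C4 side chain. The chlorohydrin (3R,4R)-4-{[4-(benzyloxy)-3-methoxyphenyl]methyl}-3-(chloromethyl)-3-hydroxyoxolan-2-one F2 forms as its lithium alkoxide and closes to the spiro-epoxide on warming to rt. The route is rejoined at 11, so step 7 is not needed.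

Step 7. The β-hydroxy lactone may fragment under amine base (retro-aldol) before sulfonylation is complete, or the strained spiro-epoxide may be opened by chloride or DBU once it has formed. The fallback sets out from 9: 1,1'-sulfonyldiimidazole and catalytic DBU in THF convert the diol into the cyclic sulfate (5S,9R)-9-{[4-(benzyloxy)-3-methoxyphenyl]methyl}-1,3,7-trioxa-2-thiaspiro[4.4]nonan-6-one 2,2-dioxide F3, an epoxide surrogate. F3 is opened at its CH2–O carbon by Grignard reagent 14 under CuI catalysis (THF, −40 °C) to the tertiary sulfate monoester (3R,4R)-3,4-bis{[4-(benzyloxy)-3-methoxyphenyl]methyl}-2-oxooxolan-3-yl hydrogen sulfate F4 (magnesium salt, not isolated). Hydrolysis with dilute H2SO4 in THF/H2O rejoins the route at 15.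

Further compounds
F1 | step 9 | (3R,4R)-4-{[4-(benzyloxy)-3-methoxyphenyl]methyl}-3-hydroxy-3-(iodomethyl)oxolan-2-one | COc1cc(C[C@@H]2COC(=O)[C@@]2(O)CI)ccc1OCc1ccccc1
F2 | step 6 | (3R,4R)-4-{[4-(benzyloxy)-3-methoxyphenyl]methyl}-3-(chloromethyl)-3-hydroxyoxolan-2-one | COc1cc(C[C@@H]2COC(=O)[C@@]2(O)CCl)ccc1OCc1ccccc1
F3 | step 7 | (5S,9R)-9-{[4-(benzyloxy)-3-methoxyphenyl]methyl}-1,3,7-trioxa-2-thiaspiro[4.4]nonan-6-one 2,2-dioxide (cyclic sulfate of diol 9) | COc1cc(C[C@@H]2COC(=O)[C@@]23COS(=O)(=O)O3)ccc1OCc1ccccc1
F4 | step 7 | (3R,4R)-3,4-bis{[4-(benzyloxy)-3-methoxyphenyl]methyl}-2-oxooxolan-3-yl hydrogen sulfate | COc1cc(C[C@@H]2COC(=O)[C@@]2(OS(=O)(=O)O)Cc2ccc(OCc3ccccc3)c(OC)c2)ccc1OCc1ccccc1
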